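## Retrosynthetic overview
1. δ-Lactone (closed last): break the acyl C1–O2 bond to give ethyl 2,4-dihydroxy-6-[(2R)-2-hydroxyalkyl]benzoate.
2. Benzene ring (formed first, same pot): Diels–Alder/retro-Diels–Alder (loss of isobutene) leads back to a 5-hydroxy-2-ynoate and the dimedone-derived 1,3-bis(silyloxy)diene.
3. C4–C(sp) bond: (R)-terminal epoxide plus lithiated ethyl propiolate/BF3.
4. The epoxide comes from (R)-epichlorohydrin and a C10 Grignard reagent. The C10 unit comes from (S)-propylene oxide and 7-chloroheptylmagnesium bromide, then O-methylation.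
5. Both C–O stereocentres come intact from the two C3 epoxides, and no bond at a stereocentre is ever broken.

Assumption: the SMILES reads as (3R)-6,8-dihydroxy-3-[(10S)-10-methoxyundecyl]-3,4-dihydroisocoumarin with nine CH2 groups between the stereocentres, and 1-bromo-7-chloroheptane is taken as a catalogue chemical.

## Route

Step 1
Reactants: 1 1-bromo-7-chloroheptane; 2 (S)-propylene oxide
Product: 4 (2S)-10-chlorodecan-2-ol, via 7-chloroheptylmagnesium bromide 3 (not isolated)
Conditions: Mg (1.05 equiv), THF, 35 °C; CuI (10 mol %), 2, −30 → 0 °C; 1 M HCl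
Reagents that add atoms: none
Why: Mg inserts into C–Br far faster than into C–Cl, and the Cu(I)-catalysed Grignard epoxide opening is an SN2 attack at the unsubstituted CH2, so the C–O stereocentre of 2 is carried unchanged into 4 as (S).

Step 2
Reactants: 4 (2S)-10-chlorodecan-2-ol
Product: 6 (9S)-1-chloro-9-methoxydecane, via sodium alkoxide 5 (not isolated)
Conditions: NaH, THF, 0 °C; MeI, rt
Reagents that add atoms: iodomethane, CI
Why: In this Williamson ether synthesis MeI reacts far faster than the remote primary chloride, and only the O–H bond changes, so the centre stays (S).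

Step 3
Reactants: 6 (9S)-1-chloro-9-methoxydecane; 7 (R)-epichlorohydrin
Product: 10 (2R)-2-[(10S)-10-methoxyundecyl]oxirane, via (9S)-9-methoxydecylmagnesium chloride 8 (not isolated), via chlorohydrin 9 (not isolated)
Conditions: Mg, I2 (cat.), THF, reflux; CuI (10 mol %), 7 (1.2 equiv), −40 → 0 °C; then 4 M aq NaOH, rt
Reagents that add atoms: none
Why: The Cu(I)-catalysed Grignard opening occurs at the epoxide CH2 of 7 and is followed by halohydrin closure (intramolecular Williamson reaction) onto CH2Cl, so the C2–O bond is never broken and (R)-7 gives the (R)-epoxide.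

Step 4
Reactants: 10 (2R)-2-[(10S)-10-methoxyundecyl]oxirane; 11 ethyl propiolate
Product: 13 ethyl (5R,15S)-5-hydroxy-15-methoxyhexadec-2-ynoate, via ethyl 3-lithiopropiolate 12 (not isolated)
Conditions: 11 (3 equiv), n-BuLi, THF, −78 °C; BF3·OEt2 (3 equiv); 10, −78 °C, 2 h; H2O
Reagents that add atoms: none
Why: In this Yamaguchi–Hirao alkynylation the BF3-activated terminal epoxide is opened by the weakly basic acetylide at the CH2 terminus at −78 °C, which leaves the carbinol centre (R) and the ester and methyl ether untouched.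

Step 5
Reactants: 14 dimedone (5,5-dimethylcyclohexane-1,3-dione)
Product: 15 5,5-dimethyl-1,3-bis(trimethylsilyloxy)cyclohexa-1,3-diene
Conditions: TMSOTf (2.2 equiv), Et3N (3 equiv), Et2O, 0 °C → rt; decant, distil
Reagents that add atoms: trimethylsilyl trifluoromethanesulfonate, C[Si](C)(C)OS(=O)(=O)C(F)(F)F
Why: Soft enolisation with double O-silylation of the 1,3-diketone gives a single diene, because the symmetry of dimedone makes both possible second deprotonations lead to the same compound.

Step 6
Reactants: 13 ethyl (5R,15S)-5-hydroxy-15-methoxyhexadec-2-ynoate; 15 5,5-dimethyl-1,3-bis(trimethylsilyloxy)cyclohexa-1,3-diene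
Product: 19 (3R)-6,8-dihydroxy-3-[(10S)-10-methoxyundecyl]-3,4-dihydro-1H-isochromen-1-one (target), via bicyclo[2.2.2]octadiene cycloadduct 16 (not isolated), via bis-TMS resorcylate 17 (not isolated), via hydroxy ester 18 (not isolated)
Conditions: 15 (4 equiv), neat, sealed tube, 150 °C, 36 h; MeOH, rt; p-TsOH·H2O (10 mol %), PhMe, 110 °C
Reagents that add atoms: none
Why: The s-cis-locked diene undergoes a normal-demand Diels–Alder reaction in which its nucleophilic CH terminus bonds to the β-carbon of the ynoate, the adduct aromatises by retro-Diels–Alder loss of isobutene (Alder–Rickert) to the 2,4-dioxygenated 6-alkylbenzoate, and after methanolysis of the aryl silyl ethers an acid-catalysed transesterification closes the δ-lactone at the acyl carbon, so C3 stays (R) and the transient bridgehead centres vanish.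

## Compound list
1 | 1-bromo-7-chloroheptane | ClCCCCCCCBr | starting material
2 | (S)-propylene oxide, (2S)-2-methyloxirane | C[C@H]1CO1 | starting material
3 | 7-chloroheptylmagnesium bromide | ClCCCCCCC[Mg]Br | intermediate
4 | (2S)-10-chlorodecan-2-ol | C[C@H](O)CCCCCCCCCl | intermediate
5 | sodium (2S)-10-chlorodecan-2-olate | C[C@H]([O-])CCCCCCCCCl.[Na+] | intermediate
6 | (9S)-1-chloro-9-methoxydecane | CO[C@@H](C)CCCCCCCCCl | intermediate
7 | (R)-epichlorohydrin, (2R)-2-(chloromethyl)oxirane | ClC[C@H]1CO1 | starting material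
8 | (9S)-9-methoxydecylmagnesium chloride | CO[C@@H](C)CCCCCCCC[Mg]Cl | intermediate
9 | (2R,12S)-1-chloro-12-methoxytridecan-2-ol | CO[C@@H](C)CCCCCCCCC[C@@H](O)CCl | intermediate
10 | (2R)-2-[(10S)-10-methoxyundecyl]oxirane | CO[C@@H](C)CCCCCCCCC[C@@H]1CO1 | intermediate
11 | ethyl propiolate | C#CC(=O)OCC | starting material
12 | ethyl 3-lithiopropiolate | [Li]C#CC(=O)OCC | intermediate
13 | ethyl (5R,15S)-5-hydroxy-15-methoxyhexadec-2-ynoate | CO[C@@H](C)CCCCCCCCC[C@@H](O)CC#CC(=O)OCC | intermediate
14 | dimedone, 5,5-dimethylcyclohexane-1,3-dione | CC1(C)CC(=O)CC(=O)C1 | starting material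
15 | 5,5-dimethyl-1,3-bis(trimethylsilyloxy)cyclohexa-1,3-diene | C[Si](C)(C)OC1=CC(O[Si](C)(C)C)=CC(C)(C)C1 | intermediate
16 | ethyl 3-[(2R,12S)-2-hydroxy-12-methoxytridecyl]-8,8-dimethyl-1,5-bis(trimethylsilyloxy)bicyclo[2.2.2]octa-2,5-diene-2-carboxylate (both bridgehead diastereomers) | CO[C@@H](C)CCCCCCCCC[C@@H](O)CC1=C(C(=O)OCC)C2(O[Si](C)(C)C)C=C(O[Si](C)(C)C)C1C(C)(C)C2 | intermediate
17 | ethyl 6-[(2R,12S)-2-hydroxy-12-methoxytridecyl]-2,4-bis(trimethylsilyloxy)benzoate | CO[C@@H](C)CCCCCCCCC[C@@H](O)Cc1cc(O[Si](C)(C)C)cc(O[Si](C)(C)C)c1C(=O)OCC | intermediate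
18 | ethyl 2,4-dihydroxy-6-[(2R,12S)-2-hydroxy-12-methoxytridecyl]benzoate | CO[C@@H](C)CCCCCCCCC[C@@H](O)Cc1cc(O)cc(O)c1C(=O)OCC | intermediate
19 | (3R)-6,8-dihydroxy-3-[(10S)-10-methoxyundecyl]-3,4-dihydro-1H-isochromen-1-one | CO[C@@H](C)CCCCCCCCC[C@@H]1Cc2cc(O)cc(O)c2C(=O)O1 | target

## Step count and risks
Total steps: 6. Longest linear sequence: 5 (steps 1, 2, 3, 4, 6). Step 5 is a one-step side branch.

**Step 6 (most at risk).**
- Risk: a β-alkyl ynoate is a sluggish dienophile, and the free carbinol can strip silyl groups from the diene at 150 °C. The excess of 15 is there to cover this.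
- The fallback sets out from 13 and comes back at 18. It changes the diene class, the way the ring aromatises and the handling of the hydroxyl.
- Compound 13 is silylated (TESCl, imidazole, DMF) to ethyl (5R,15S)-15-methoxy-5-(triethylsilyloxy)hexadec-2-ynoate F1.
- F1 is heated in toluene at 110 °C with commercial 1-methoxy-1,3-bis(trimethylsilyloxy)buta-1,3-diene (Chan's diene). This gives the Diels–Alder adduct ethyl 6-methoxy-2-[(2R,12S)-12-methoxy-2-(triethylsilyloxy)tridecyl]-4,6-bis(trimethylsilyloxy)cyclohexa-1,4-diene-1-carboxylate F2.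
- F2 aromatises by eliminating methanol rather than by cycloreversion. Brief treatment with MeOH then gives ethyl 2,4-dihydroxy-6-[(2R,12S)-12-methoxy-2-(triethylsilyloxy)tridecyl]benzoate F3.
- p-TsOH in MeOH removes the TES group to give 18, which lactonises to 19 as in step 6.

**Step 4.**
- Risk: lithiated propiolate is thermally fragile, and BF3-promoted opening can give modest conversion.
- The fallback sets out from 10 and comes back at 13. It builds the ynoate as C2 + C1 instead of from a C3 nucleophile.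
- Lithium acetylide–ethylenediamine in DMSO at rt opens 10 at the terminal carbon to give (4R,14S)-14-methoxypentadec-1-yn-4-ol F4.
- The dianion of F4 (n-BuLi, 2.2 equiv, THF, −78 °C) is carboxylated with CO2 to give (5R,15S)-5-hydroxy-15-methoxyhexadec-2-ynoic acid F5.
- Alkylation of the carboxylate (EtI, K2CO3, DMF) gives 13.

**Step 3.**
- Risk: Grignard formation from the primary chloride may be slow or accompanied by Wurtz coupling, and magnesium chloride can scramble epichlorohydrin.
- The fallback sets out from 6 and 7 and comes back at 10. It joins the halves by olefin metathesis instead of by a Grignard reaction of the valuable fragment.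
- E2 elimination of 6 (KOt-Bu, THF/DMSO, 50 °C) gives (9S)-9-methoxydec-1-ene F6.
- Separately, 7 reacts with commercial vinylmagnesium bromide (CuI cat.) to give (2R)-1-chloropent-4-en-2-ol F7, which NaOH closes to (2R)-2-allyloxirane F8.
- Cross-metathesis of F6 with excess F8 (achiral Grubbs second-generation catalyst, CH2Cl2, 40 °C) gives (2R)-2-[(2E,10S)-10-methoxyundec-2-en-1-yl]oxirane F9.
- Hydrogenation of the isolated alkene (H2, Pd/C, EtOAc) gives 10.

## Further compounds
F1 | step 6 | ethyl (5R,15S)-15-methoxy-5-(triethylsilyloxy)hexadec-2-ynoate | CO[C@@H](C)CCCCCCCCC[C@@H](O[Si](CC)(CC)CC)CC#CC(=O)OCC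
F2 | step 6 | ethyl 6-methoxy-2-[(2R,12S)-12-methoxy-2-(triethylsilyloxy)tridecyl]-4,6-bis(trimethylsilyloxy)cyclohexa-1,4-diene-1-carboxylate | CO[C@@H](C)CCCCCCCCC[C@@H](O[Si](CC)(CC)CC)CC1=C(C(=O)OCC)C(OC)(O[Si](C)(C)C)C=C(O[Si](C)(C)C)C1
F3 | step 6 | ethyl 2,4-dihydroxy-6-[(2R,12S)-12-methoxy-2-(triethylsilyloxy)tridecyl]benzoate | CO[C@@H](C)CCCCCCCCC[C@@H](O[Si](CC)(CC)CC)Cc1cc(O)cc(O)c1C(=O)OCC
F4 | step 4 | (4R,14S)-14-methoxypentadec-1-yn-4-ol | CO[C@@H](C)CCCCCCCCC[C@@H](O)CC#C
F5 | step 4 | (5R,15S)-5-hydroxy-15-methoxyhexadec-2-ynoic acid | CO[C@@H](C)CCCCCCCCC[C@@H](O)CC#CC(=O)O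
F6 | step 3 | (9S)-9-methoxydec-1-ene | CO[C@@H](C)CCCCCCC=C
F7 | step 3 | (2R)-1-chloropent-4-en-2-ol | C=CC[C@@H](O)CCl
F8 | step 3 | (2R)-2-allyloxirane | C=CC[C@@H]1CO1
F9 | step 3 | (2R)-2-[(2E,10S)-10-methoxyundec-2-en-1-yl]oxirane | CO[C@@H](C)CCCCCC/C=C/C[C@@H]1CO1
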